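**Remark on the chemistry.** The target has no stereocentre and no stereogenic double bond. It is achiral, so no stereocontrol is needed. 1,3,5-Tris(benzyloxy)benzene is taken as a purchasable phloroglucinol ether.

## Retrosynthetic overview

1. Target 13 ⇐ 12 by hydrogenolysis of the three benzyl ethers on the phloroglucinol ring (last step, neutral, spares the aryl acetate).
2. Key disconnection: the acetylated resorcinol ring (aromatic C–OAc, C–CH2R and C–OH on three neighbouring carbons) is not made from a resorcinol. It comes from dehydrogenative aromatization of enol acetate 10 of a 2-alkylcyclohexane-1,3-dione: the acetyl group sits on the only enol oxygen before the ring is aromatic, and the ring C=O becomes the free phenol. One of five phenolic oxygens is thus acetylated without ever having to be told apart from the others.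
3. 10 ⇐ dione 9 ⇐ cyclohexane-1,3-dione 7 + keto aldehyde 6 by reductive Knoevenagel alkylation (forms the ring C2–CH2 bond).
4. 6 ⇐ bromo ketone 4 ⇐ 11-bromoundecanoic acid 1 + 1,3,5-tris(benzyloxy)benzene 2 by Friedel–Crafts acylation (forms the aryl–C(=O) bond).
5. Order of rings: no ring is closed by bond formation. The phloroglucinol ring enters as an arene in step 1; the second six-membered ring enters as a dione in step 3 and becomes aromatic in step 5.

Key step: step 5

## Route

Step 1
Reactants: 1 11-bromoundecanoic acid; 2 1,3,5-tris(benzyloxy)benzene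
Product: 4 11-bromo-1-[2,4,6-tris(benzyloxy)phenyl]undecan-1-one, via acyl trifluoroacetate 3 (not isolated)
Conditions: TFAA (1.3 equiv), CH2Cl2, 0 °C; then 2, 0 °C to rt; aq. NaHCO3 work-up
Reagents that add atoms: none
Why: Friedel–Crafts acylation by a mixed carboxylic–trifluoroacetic anhydride; the triply alkoxy-activated arene should be acylated without a Lewis acid, so the benzyl ethers should survive, and the three free ring positions are equivalent.

Step 2
Reactants: 4 11-bromo-1-[2,4,6-tris(benzyloxy)phenyl]undecan-1-one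
Product: 6 11-oxo-11-[2,4,6-tris(benzyloxy)phenyl]undecanal, via alkoxytrimethylammonium bromide 5 (not isolated)
Conditions: anhydrous Me3NO (4 equiv), DMSO, rt to 40 °C
Reagents that add atoms: trimethylamine N-oxide, C[N+](C)(C)[O-]
Why: N-oxide variant of the Kornblum oxidation; SN2 displacement of the primary bromide by the N-oxide oxygen and base-induced loss of trimethylamine from the alkoxyammonium salt should give the aldehyde without touching the hindered aryl ketone.

Step 3
Reactants: 6 11-oxo-11-[2,4,6-tris(benzyloxy)phenyl]undecanal; 7 cyclohexane-1,3-dione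
Product: 9 2-{11-oxo-11-[2,4,6-tris(benzyloxy)phenyl]undecyl}cyclohexane-1,3-dione, via alkylidene dione 8 (not isolated)
Conditions: diethyl 2,6-dimethyl-1,4-dihydropyridine-3,5-dicarboxylate (Hantzsch ester, 1.1 equiv), L-proline (10 mol %), CH2Cl2, rt
Reagents that add atoms: none
Why: Organocatalytic three-component reductive alkylation (Knoevenagel condensation, then transfer hydrogenation by the Hantzsch ester); the acidic dione condenses at C2 and the electron-poor alkylidene dione should be reduced before it can add a second dione, which avoids the C- versus O-alkylation problem of alkyl halides.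

Step 4
Reactants: 9 2-{11-oxo-11-[2,4,6-tris(benzyloxy)phenyl]undecyl}cyclohexane-1,3-dione
Product: 10 3-oxo-2-{11-oxo-11-[2,4,6-tris(benzyloxy)phenyl]undecyl}cyclohex-1-en-1-yl acetate
Conditions: Ac2O (1.5 equiv), pyridine, CH2Cl2, 0 °C
Reagents that add atoms: acetic anhydride, CC(=O)OC(C)=O
Why: O-acylation of a 2-substituted cyclic 1,3-dione; with C2 blocked the enol oxygen is the only acylation site, and because the dione is symmetrical only one enol acetate can form.

Step 5
Reactants: 10 3-oxo-2-{11-oxo-11-[2,4,6-tris(benzyloxy)phenyl]undecyl}cyclohex-1-en-1-yl acetate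
Product: 12 3-hydroxy-2-{11-oxo-11-[2,4,6-tris(benzyloxy)phenyl]undecyl}phenyl acetate, via cross-conjugated dienone 11 (not isolated)
Conditions: Pd(TFA)2 (5 mol %), 2-(dimethylamino)pyridine (10 mol %), TsOH (20 mol %), O2 (1 atm), 3 Å MS, DMSO, 80 °C
Reagents that add atoms: none
Why: Proposed new method: Pd(II) is expected to palladate the α′-carbon (ring C6) of the β-acetoxy enone through its enol, β-hydride elimination from C5 should then give the cross-conjugated dienone 11, which tautomerizes under the acid co-catalyst to the phenol while O2 reoxidizes the Pd–H species; the closest known reaction type is the Pd(II)-catalysed aerobic dehydrogenation of 2- and 3-substituted cyclohex-2-enones to phenols, applied here to a vinylogous anhydride. No ring is closed and no stereocentre is formed: the six-membered carbocycle bought as cyclohexane-1,3-dione becomes the benzene ring, the ring carbonyl oxygen becomes the free phenol and the enol oxygen keeps its acetyl group, so the ArO–Ac / ArO–H pattern on either side of the alkyl-bearing carbon is fixed by construction. Both conceivable dienones (2,5- or 2,4-) would tautomerize to the same phenol, so the site of dehydrogenation within the ring does not matter. The step needs chemoselectivity for the ring α′-C–H bonds over the α-CH2 of the acyclic aryl ketone, which should follow from the low reactivity of acyclic ketones in this catalyst system and from the shielding of that carbonyl between two ortho benzyloxy groups. It also needs the acetyl group to stay on oxygen, for which the water formed is taken up by molecular sieves and the acid loading is kept low.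

Step 6
Reactants: 12 3-hydroxy-2-{11-oxo-11-[2,4,6-tris(benzyloxy)phenyl]undecyl}phenyl acetate
Product: 13 3-hydroxy-2-[11-oxo-11-(2,4,6-trihydroxyphenyl)undecyl]phenyl acetate
Conditions: H2 (1 atm), 10 % Pd/C, EtOAc, rt
Reagents that add atoms: none
Why: Hydrogenolysis of aryl benzyl ethers over Pd/C under neutral conditions in a non-nucleophilic solvent should leave the aryl acetate and the hydrogen-bonded acylphloroglucinol ketone intact.

## Compound list

1 | 11-bromoundecanoic acid | OC(=O)CCCCCCCCCCBr | starting material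
2 | 1,3,5-tris(benzyloxy)benzene | c1ccc(COc2cc(OCc3ccccc3)cc(OCc3ccccc3)c2)cc1 | starting material
3 | 11-bromoundecanoic trifluoroacetic anhydride (not isolated) | O=C(CCCCCCCCCCBr)OC(=O)C(F)(F)F | intermediate
4 | 11-bromo-1-[2,4,6-tris(benzyloxy)phenyl]undecan-1-one | BrCCCCCCCCCCC(=O)c1c(OCc2ccccc2)cc(OCc2ccccc2)cc1OCc1ccccc1 | intermediate
5 | trimethyl({11-oxo-11-[2,4,6-tris(benzyloxy)phenyl]undecyl}oxy)ammonium bromide (not isolated) | C[N+](C)(C)OCCCCCCCCCCC(=O)c1c(OCc2ccccc2)cc(OCc2ccccc2)cc1OCc1ccccc1.[Br-] | intermediate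
6 | 11-oxo-11-[2,4,6-tris(benzyloxy)phenyl]undecanal | O=CCCCCCCCCCC(=O)c1c(OCc2ccccc2)cc(OCc2ccccc2)cc1OCc1ccccc1 | intermediate
7 | cyclohexane-1,3-dione | O=C1CCCC(=O)C1 | starting material
8 | 2-{11-oxo-11-[2,4,6-tris(benzyloxy)phenyl]undecylidene}cyclohexane-1,3-dione (not isolated) | O=C1CCCC(=O)C1=CCCCCCCCCCC(=O)c1c(OCc2ccccc2)cc(OCc2ccccc2)cc1OCc1ccccc1 | intermediate
9 | 2-{11-oxo-11-[2,4,6-tris(benzyloxy)phenyl]undecyl}cyclohexane-1,3-dione (drawn as the diketo tautomer) | O=C1CCCC(=O)C1CCCCCCCCCCC(=O)c1c(OCc2ccccc2)cc(OCc2ccccc2)cc1OCc1ccccc1 | intermediate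
10 | 3-oxo-2-{11-oxo-11-[2,4,6-tris(benzyloxy)phenyl]undecyl}cyclohex-1-en-1-yl acetate | CC(=O)OC1=C(CCCCCCCCCCC(=O)c2c(OCc3ccccc3)cc(OCc3ccccc3)cc2OCc2ccccc2)C(=O)CCC1 | intermediate
11 | 3-oxo-2-{11-oxo-11-[2,4,6-tris(benzyloxy)phenyl]undecyl}cyclohexa-1,4-dien-1-yl acetate (not isolated) | CC(=O)OC1=C(CCCCCCCCCCC(=O)c2c(OCc3ccccc3)cc(OCc3ccccc3)cc2OCc2ccccc2)C(=O)C=CC1 | intermediate
12 | 3-hydroxy-2-{11-oxo-11-[2,4,6-tris(benzyloxy)phenyl]undecyl}phenyl acetate | CC(=O)Oc1cccc(O)c1CCCCCCCCCCC(=O)c1c(OCc2ccccc2)cc(OCc2ccccc2)cc1OCc1ccccc1 | intermediate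
13 | 3-hydroxy-2-[11-oxo-11-(2,4,6-trihydroxyphenyl)undecyl]phenyl acetate | CC(=O)Oc1cccc(O)c1CCCCCCCCCCC(=O)c1c(O)cc(O)cc1O | target

## Step count and risks

Total step count: 6. Longest linear sequence: 6 steps.

Steps most likely to fail:

**Step 5 (Proposed new method).** The acetyl group may be lost from the enol oxygen by hydrolysis, or passed on to phenol already formed, before dehydrogenation is complete; palladation of the β-acyloxy enone may also be too slow. The fallback sets out from 9 and comes back at 12, with the arene made first and the oxygens differentiated afterwards by known chemistry. N-Bromosuccinimide (1 equiv, CH2Cl2, 0 °C) should brominate C2 of 9 to give 2-bromo-2-{11-oxo-11-[2,4,6-tris(benzyloxy)phenyl]undecyl}cyclohexane-1,3-dione F1. Heating in DMF with catalytic HCl (halogenation–dehydrohalogenation aromatization of 2-alkylcyclohexane-1,3-diones) should give the symmetrical 1-[2,4,6-tris(benzyloxy)phenyl]-11-(2,6-dihydroxyphenyl)undecan-1-one F2. One equivalent of Ac2O in pyridine should then give 12 in a statistical monoacetylation. Unreacted F2 is reused, and the doubly acetylated 2-{11-oxo-11-[2,4,6-tris(benzyloxy)phenyl]undecyl}-1,3-phenylene diacetate F3 is returned to F2 with K2CO3 in MeOH.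

**Step 2.** Elimination of HBr, or base-induced self-condensation of the aldehyde as it forms, may compete with the oxidation. The fallback sets out from 4 and comes back at 6, passing through the alcohol oxidation level. KOAc in DMF should give 11-oxo-11-[2,4,6-tris(benzyloxy)phenyl]undecyl acetate F4. K2CO3 in MeOH should give 11-hydroxy-1-[2,4,6-tris(benzyloxy)phenyl]undecan-1-one F5. Dess–Martin periodinane in CH2Cl2 should then give 6.

**Step 1.** A benzyl group ortho to the new ketone may be lost under the acidic conditions, or the arene may be trifluoroacetylated instead. The fallback sets out from 2 (and 1) and comes back at 4, replacing the electrophilic acylation by an organolithium addition. N-Bromosuccinimide in CH2Cl2 should convert 2 into 2-bromo-1,3,5-tris(benzyloxy)benzene F6. Bromine–lithium exchange (n-BuLi, THF, −78 °C) should give [2,4,6-tris(benzyloxy)phenyl]lithium F7. This is added at −78 °C to 11-bromo-N-methoxy-N-methylundecanamide F8, made from 1 with 1,1'-carbonyldiimidazole and N,O-dimethylhydroxylamine hydrochloride. Aqueous NH4Cl work-up should release 4.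

## Further compounds

F1 | step 5 | 2-bromo-2-{11-oxo-11-[2,4,6-tris(benzyloxy)phenyl]undecyl}cyclohexane-1,3-dione | O=C1CCCC(=O)C1(Br)CCCCCCCCCCC(=O)c1c(OCc2ccccc2)cc(OCc2ccccc2)cc1OCc1ccccc1
F2 | step 5 | 1-[2,4,6-tris(benzyloxy)phenyl]-11-(2,6-dihydroxyphenyl)undecan-1-one | Oc1cccc(O)c1CCCCCCCCCCC(=O)c1c(OCc2ccccc2)cc(OCc2ccccc2)cc1OCc1ccccc1
F3 | step 5 | 2-{11-oxo-11-[2,4,6-tris(benzyloxy)phenyl]undecyl}-1,3-phenylene diacetate | CC(=O)Oc1cccc(OC(C)=O)c1CCCCCCCCCCC(=O)c1c(OCc2ccccc2)cc(OCc2ccccc2)cc1OCc1ccccc1
F4 | step 2 | 11-oxo-11-[2,4,6-tris(benzyloxy)phenyl]undecyl acetate | CC(=O)OCCCCCCCCCCC(=O)c1c(OCc2ccccc2)cc(OCc2ccccc2)cc1OCc1ccccc1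
F5 | step 2 | 11-hydroxy-1-[2,4,6-tris(benzyloxy)phenyl]undecan-1-one | OCCCCCCCCCCC(=O)c1c(OCc2ccccc2)cc(OCc2ccccc2)cc1OCc1ccccc1
F6 | step 1 | 2-bromo-1,3,5-tris(benzyloxy)benzene | Brc1c(OCc2ccccc2)cc(OCc2ccccc2)cc1OCc1ccccc1
F7 | step 1 | [2,4,6-tris(benzyloxy)phenyl]lithium | [Li]c1c(OCc2ccccc2)cc(OCc2ccccc2)cc1OCc1ccccc1
F8 | step 1 | 11-bromo-N-methoxy-N-methylundecanamide | CON(C)C(=O)CCCCCCCCCCBr
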